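**Strategy.** The lower flavan unit is disconnected at C3–C4 of its pyran ring (ring F). C4 is a benzylic methylene on the phloroglucinol ring D and C3 carries oxygen, so the pair is the retron of a C3=C4 olefin. Ring-closing metathesis between a ring-D vinyl group and the vinyl group of an (S)-aryl 1-arylallyl ether (C2 set by iridium-catalysed allylic etherification) closes ring F as a flav-3-ene in one operation. Hydroboration, oxidation and L-Selectride reduction give the 2,3-cis alcohol; C8 bromination, double galloylation, 4β→6 Friedel–Crafts coupling with bromine-capped epiafzelechin and global hydrogenolysis complete the synthesis.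

Key step: step 9

Remarks and assumptions
- Flavan numbering is used within each unit (O1, C2, C3, C4, C4a, C5–C8, C8a; primed numbers for the aryl ring on C2). Upper unit: rings A (benzo), C (pyran), B (aryl). Lower unit: rings D (benzo), F (pyran), E (aryl).
- Assumption: (−)-epiafzelechin (21) is bought as a catalogue natural product (chiral pool). The lower unit is made de novo because its 3′-oxygen must be distinguished from O4′ and O5′.
- Assumption: L = O,O′-(1,1′-binaphthalene-2,2′-diyl) N,N-bis(1-phenylethyl)phosphoramidite. Both antipodes are commercial; the antipode that gives the (S)-ether 11 is selected in a first run.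

**Route**

Step 1
Reactants: 1 3,4,5-trihydroxybenzaldehyde
Product: 2 7-hydroxy-2,2-diphenyl-1,3-benzodioxole-5-carbaldehyde
Conditions: Ph2CCl2 (1.1 equiv), K2CO3, MeCN, rt
Reagents that add atoms: dichlorodiphenylmethane ClC(Cl)(c1ccccc1)c1ccccc1
Why: Catechol ketalisation with a gem-dichloride; the two possible vicinal pairs are equivalent by symmetry, so a single diphenylmethylene ketal forms and one meta-hydroxyl (the future O3′) stays free.

Step 2
Reactants: 2 7-hydroxy-2,2-diphenyl-1,3-benzodioxole-5-carbaldehyde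
Product: 3 2,2-diphenyl-7-(triisopropylsilyloxy)-1,3-benzodioxole-5-carbaldehyde
Conditions: i-Pr3SiCl, imidazole, DMF, rt to 40 °C
Reagents that add atoms: chlorotriisopropylsilane CC(C)[Si](Cl)(C(C)C)C(C)C
Why: Silylation of the only free phenol; the bulky aryl silyl ether should survive the later hydride, base and oxidation steps and is later removed by fluoride without touching benzyl ethers or the ketal.

Step 3
Reactants: 3 2,2-diphenyl-7-(triisopropylsilyloxy)-1,3-benzodioxole-5-carbaldehyde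
Product: 4 ethyl (E)-3-[2,2-diphenyl-7-(triisopropylsilyloxy)-1,3-benzodioxol-5-yl]acrylate
Conditions: Ph3P=CHCO2Et, toluene, 80 °C
Reagents that add atoms: ethyl (triphenylphosphoranylidene)acetate CCOC(=O)C=P(c1ccccc1)(c1ccccc1)c1ccccc1
Why: Wittig olefination with a stabilised ylide under neutral conditions, which is E-selective.

Step 4
Reactants: 4 ethyl (E)-3-[2,2-diphenyl-7-(triisopropylsilyloxy)-1,3-benzodioxol-5-yl]acrylate
Product: 5 (E)-3-[2,2-diphenyl-7-(triisopropylsilyloxy)-1,3-benzodioxol-5-yl]prop-2-en-1-ol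
Conditions: i-Bu2AlH (2.5 equiv), CH2Cl2, −78 °C; aq. KNaC4H4O6 (potassium sodium tartrate)
Reagents that add atoms: none
Why: 1,2-Reduction of an α,β-unsaturated ester to the allylic alcohol by i-Bu2AlH, with the olefin geometry retained.

Step 5
Reactants: 5 (E)-3-[2,2-diphenyl-7-(triisopropylsilyloxy)-1,3-benzodioxol-5-yl]prop-2-en-1-ol
Product: 6 (E)-3-[2,2-diphenyl-7-(triisopropylsilyloxy)-1,3-benzodioxol-5-yl]allyl methyl carbonate
Conditions: ClCO2Me, pyridine, CH2Cl2, 0 °C
Reagents that add atoms: methyl chloroformate COC(Cl)=O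
Why: O-Acylation of a primary allylic alcohol gives the linear carbonate required for iridium-catalysed allylic substitution.

Step 6
Reactants: 7 2,4,6-trihydroxybenzaldehyde
Product: 8 2,4-bis(benzyloxy)-6-hydroxybenzaldehyde
Conditions: BnBr (2.05 equiv), K2CO3, DMF, 0 °C to rt
Reagents that add atoms: benzyl bromide BrCc1ccccc1
Why: Williamson etherification; the para-hydroxyl and one of the two equivalent ortho-hydroxyls react, while the last hydroxyl, hydrogen-bonded to the aldehyde, is the least nucleophilic and should remain.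

Step 7
Reactants: 8 2,4-bis(benzyloxy)-6-hydroxybenzaldehyde
Product: 9 3,5-bis(benzyloxy)-2-vinylphenol
Conditions: Ph3PCH3Br (2.5 equiv), KOt-Bu (3.5 equiv), THF, 0 °C to rt; aq. NH4Cl
Reagents that add atoms: methyltriphenylphosphonium bromide C[P+](c1ccccc1)(c1ccccc1)c1ccccc1.[Br-]
Why: Wittig methylenation of a salicylaldehyde with excess ylide (the first equivalent of base forms the phenoxide) gives the ortho-vinylphenol that carries the future C4.

Step 8
Reactants: 9 3,5-bis(benzyloxy)-2-vinylphenol, 6 (E)-3-[2,2-diphenyl-7-(triisopropylsilyloxy)-1,3-benzodioxol-5-yl]allyl methyl carbonate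
Product: 11 (S)-1,5-bis(benzyloxy)-3-{1-[2,2-diphenyl-7-(triisopropylsilyloxy)-1,3-benzodioxol-5-yl]allyloxy}-2-vinylbenzene, via sodium aryloxide 10 (not isolated)
Conditions: NaH (1.0 equiv relative to 9), THF, 0 °C; then 6, [Ir(cod)Cl]2 (2 mol %), phosphoramidite L (4 mol %, antipode giving (S)-11), THF, 50 °C
Reagents that add atoms: sodium hydride [Na+].[H-] (sodium of 10)
Why: Iridium-catalysed asymmetric allylic etherification; the cyclometalated iridium–phosphoramidite allyl complex is attacked by the aryloxide at its aryl-substituted terminus from the face fixed by the ligand, which forms the O1–C2 bond and sets C2 as (S) (the spatial arrangement of 2R in the final flavan).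

Step 9
Reactants: 11 (S)-1,5-bis(benzyloxy)-3-{1-[2,2-diphenyl-7-(triisopropylsilyloxy)-1,3-benzodioxol-5-yl]allyloxy}-2-vinylbenzene
Product: 12 (2S)-5,7-bis(benzyloxy)-2-[2,2-diphenyl-7-(triisopropylsilyloxy)-1,3-benzodioxol-5-yl]-2H-chromene
Conditions: second-generation Grubbs catalyst RuCl2(=CHPh)(H2IMes)(PCy3) (5 mol %), CH2Cl2 (0.01 M), 40 °C, dark
Reagents that add atoms: none
Why: Olefin metathesis by the Chauvin mechanism: the ruthenium benzylidene exchanges onto the unhindered allylic vinyl group, the new alkylidene adds [2+2] to the ring-D styrene, and the metallacyclobutane cycloreverts to release ethene and the C3=C4 double bond, so the C3–C4 bond is itself the ring-closing bond. The closest known reaction is the ring-closing metathesis of 1-arylallyl ethers of 2-vinylphenols to 2-aryl-2H-chromenes. Ring F closes as a six-membered ring with both olefin carbons inside the ring, and no other ring size is available to the diene. No stereocenter is created; C2 from step 8 is untouched because the conditions are neutral and C2–H is neither deprotonated nor ionised. The step needs ring closure to outrun cross-metathesis and needs C2 to keep its configuration: the six-membered ring, high dilution and the absence of any other olefin (only silyl, benzyl and ketal protecting groups) secure the first, and exclusion of light and acid at 40 °C or below secures the second.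

Step 10
Reactants: 12 (2S)-5,7-bis(benzyloxy)-2-[2,2-diphenyl-7-(triisopropylsilyloxy)-1,3-benzodioxol-5-yl]-2H-chromene
Product: 14 (2R,3S)-5,7-bis(benzyloxy)-2-[2,2-diphenyl-7-(triisopropylsilyloxy)-1,3-benzodioxol-5-yl]chroman-3-ol, via alkylborane 13 (not isolated)
Conditions: BH3·THF, THF, 0 °C to rt; then 30 % H2O2, aq. NaOAc, 0 °C to rt
Reagents that add atoms: borane B (boron of 13); hydrogen peroxide OO (oxygen of 14)
Why: Hydroboration–oxidation; boron adds to C3 (the carbon remote from the ring-D arene) from the face opposite the C2 aryl group and is oxidised with retention, so O3 is introduced trans to the aryl group (3S).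

Step 11
Reactants: 14 (2R,3S)-5,7-bis(benzyloxy)-2-[2,2-diphenyl-7-(triisopropylsilyloxy)-1,3-benzodioxol-5-yl]chroman-3-ol
Product: 15 (2R)-5,7-bis(benzyloxy)-2-[2,2-diphenyl-7-(triisopropylsilyloxy)-1,3-benzodioxol-5-yl]chroman-3-one
Conditions: Dess–Martin periodinane, NaHCO3, CH2Cl2, 0 °C to rt
Reagents that add atoms: none
Why: Dess–Martin oxidation under buffered, non-basic conditions, as used for benzylated catechins, gives the flavan-3-one without enolisation at C2.

Step 12
Reactants: 15 (2R)-5,7-bis(benzyloxy)-2-[2,2-diphenyl-7-(triisopropylsilyloxy)-1,3-benzodioxol-5-yl]chroman-3-one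
Product: 16 (2R,3R)-5,7-bis(benzyloxy)-2-[2,2-diphenyl-7-(triisopropylsilyloxy)-1,3-benzodioxol-5-yl]chroman-3-ol
Conditions: LiBH(s-Bu)3 (L-Selectride), LiBr, THF, −78 °C; aq. NH4Cl
Reagents that add atoms: none
Why: Reduction with a bulky hydride that enters from the face opposite the equatorial C2 aryl group, giving the axial alcohol cis to the aryl group (3R, the epi series).

Step 13
Reactants: 16 (2R,3R)-5,7-bis(benzyloxy)-2-[2,2-diphenyl-7-(triisopropylsilyloxy)-1,3-benzodioxol-5-yl]chroman-3-ol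
Product: 17 (2R,3R)-8-bromo-5,7-bis(benzyloxy)-2-[2,2-diphenyl-7-(triisopropylsilyloxy)-1,3-benzodioxol-5-yl]chroman-3-ol
Conditions: NBS (1.05 equiv), CH2Cl2, −78 to 0 °C
Reagents that add atoms: N-bromosuccinimide O=C1CCC(=O)N1Br
Why: Electrophilic aromatic bromination; ring D is far more activated than ring E, and C8 is brominated in preference to C6 as in benzylated epicatechin, which caps C8 and leaves C6 as the only nucleophilic site.

Step 14
Reactants: 17 (2R,3R)-8-bromo-5,7-bis(benzyloxy)-2-[2,2-diphenyl-7-(triisopropylsilyloxy)-1,3-benzodioxol-5-yl]chroman-3-ol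
Product: 18 (2R,3R)-8-bromo-5,7-bis(benzyloxy)-2-(7-hydroxy-2,2-diphenyl-1,3-benzodioxol-5-yl)chroman-3-ol
Conditions: Bu4NF, AcOH, THF, 0 °C
Reagents that add atoms: none
Why: Fluoride-mediated cleavage of the aryl silyl ether frees O3′ alone; benzyl ethers, the ketal and the aryl bromide are inert.

Step 15
Reactants: 18 (2R,3R)-8-bromo-5,7-bis(benzyloxy)-2-(7-hydroxy-2,2-diphenyl-1,3-benzodioxol-5-yl)chroman-3-ol, 19 3,4,5-tris(benzyloxy)benzoic acid
Product: 20 (2R,3R)-8-bromo-5,7-bis(benzyloxy)-2-{2,2-diphenyl-7-[3,4,5-tris(benzyloxy)benzoyloxy]-1,3-benzodioxol-5-yl}chroman-3-yl 3,4,5-tris(benzyloxy)benzoate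
Conditions: 19 (3 equiv), DCC (3 equiv), DMAP (0.5 equiv), CH2Cl2, rt
Reagents that add atoms: none
Why: Double Steglich esterification installs both protected galloyl groups at once on the only two free hydroxyls (O3 and O3′), with C3 unchanged.

Step 16
Reactants: 21 (−)-epiafzelechin
Product: 22 (2R,3R)-5,7-bis(benzyloxy)-2-[4-(benzyloxy)phenyl]chroman-3-ol
Conditions: BnBr (3.3 equiv), K2CO3, DMF, 0 °C to rt, argon
Reagents that add atoms: benzyl bromide BrCc1ccccc1
Why: Williamson benzylation with a carbonate base is selective for the three phenols over the secondary alcohol.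

Step 17
Reactants: 22 (2R,3R)-5,7-bis(benzyloxy)-2-[4-(benzyloxy)phenyl]chroman-3-ol
Product: 23 4β-(2-ethoxyethoxy)-5,7,4′-tri-O-benzylepiafzelechin
Conditions: DDQ (2 equiv), 2-ethoxyethanol (5 equiv), CH2Cl2, rt
Reagents that add atoms: 2-ethoxyethanol CCOCCO
Why: Benzylic oxidation by DDQ; hydride abstraction from C4 gives a cation stabilised by ring A, which the alcohol traps trans to the 3-hydroxyl (4β).

Step 18
Reactants: 23 4β-(2-ethoxyethoxy)-5,7,4′-tri-O-benzylepiafzelechin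
Product: 24 6,8-dibromo-4β-(2-ethoxyethoxy)-5,7,4′-tri-O-benzylepiafzelechin
Conditions: NBS (2.1 equiv), CH2Cl2, −40 to 0 °C
Reagents that add atoms: N-bromosuccinimide O=C1CCC(=O)N1Br
Why: Twofold electrophilic bromination of ring A caps C6 and C8, so the electrophile cannot condense with itself; the mono-oxygenated ring B is not attacked.

Step 19
Reactants: 24 6,8-dibromo-4β-(2-ethoxyethoxy)-5,7,4′-tri-O-benzylepiafzelechin, 20 (2R,3R)-8-bromo-5,7-bis(benzyloxy)-2-{2,2-diphenyl-7-[3,4,5-tris(benzyloxy)benzoyloxy]-1,3-benzodioxol-5-yl}chroman-3-yl 3,4,5-tris(benzyloxy)benzoate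
Product: 25 fully protected tribromo dimer (6,8-dibromo-5,7,4′-tri-O-benzylepiafzelechin linked 4β→6 to unit 20)
Conditions: TMSOTf (0.3 equiv), 4 Å molecular sieves, CH2Cl2, −78 to −30 °C; aq. NaHCO3
Reagents that add atoms: none
Why: Lewis-acid ionisation of the C4 ether and Friedel–Crafts attack by the only free ring-D position of 20 (C6, since C8 is bromine-capped); the arene approaches the C4 cation anti to the axial 3-hydroxyl, setting the upper C4 as 4β (3,4-trans).

Step 20
Reactants: 25 fully protected tribromo dimer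
Product: 26 (−)-epiafzelechin-(4β→6)-(−)-epigallocatechin 3,3′-di-O-gallate
Conditions: H2 (1 atm), Pd(OH)2/C, NaOAc (3.3 equiv), THF/MeOH/H2O, rt; filtration, Sephadex LH-20
Reagents that add atoms: none
Why: Catalytic hydrogenolysis removes the eleven benzyl ethers, the diphenylmethylene ketal and the three aryl bromides in one operation, with acetate buffering the HBr so that neither the interflavan bond nor the gallate positions are disturbed.

**Compound list**

1 | 3,4,5-trihydroxybenzaldehyde | O=Cc1cc(O)c(O)c(O)c1 | starting material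
2 | 7-hydroxy-2,2-diphenyl-1,3-benzodioxole-5-carbaldehyde | O=Cc1cc(O)c2OC(c3ccccc3)(c3ccccc3)Oc2c1 | intermediate
3 | 2,2-diphenyl-7-(triisopropylsilyloxy)-1,3-benzodioxole-5-carbaldehyde | O=Cc1cc(O[Si](C(C)C)(C(C)C)C(C)C)c2OC(c3ccccc3)(c3ccccc3)Oc2c1 | intermediate
4 | ethyl (E)-3-[2,2-diphenyl-7-(triisopropylsilyloxy)-1,3-benzodioxol-5-yl]acrylate | CCOC(=O)/C=C/c1cc(O[Si](C(C)C)(C(C)C)C(C)C)c2OC(c3ccccc3)(c3ccccc3)Oc2c1 | intermediate
5 | (E)-3-[2,2-diphenyl-7-(triisopropylsilyloxy)-1,3-benzodioxol-5-yl]prop-2-en-1-ol | OC/C=C/c1cc(O[Si](C(C)C)(C(C)C)C(C)C)c2OC(c3ccccc3)(c3ccccc3)Oc2c1 | intermediate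
6 | (E)-3-[2,2-diphenyl-7-(triisopropylsilyloxy)-1,3-benzodioxol-5-yl]allyl methyl carbonate | COC(=O)OC/C=C/c1cc(O[Si](C(C)C)(C(C)C)C(C)C)c2OC(c3ccccc3)(c3ccccc3)Oc2c1 | intermediate
7 | 2,4,6-trihydroxybenzaldehyde | O=Cc1c(O)cc(O)cc1O | starting material
8 | 2,4-bis(benzyloxy)-6-hydroxybenzaldehyde | O=Cc1c(O)cc(OCc2ccccc2)cc1OCc1ccccc1 | intermediate
9 | 3,5-bis(benzyloxy)-2-vinylphenol | C=Cc1c(O)cc(OCc2ccccc2)cc1OCc1ccccc1 | intermediate
10 | sodium 3,5-bis(benzyloxy)-2-vinylphenoxide | C=Cc1c([O-])cc(OCc2ccccc2)cc1OCc1ccccc1.[Na+] | intermediate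
11 | (S)-1,5-bis(benzyloxy)-3-{1-[2,2-diphenyl-7-(triisopropylsilyloxy)-1,3-benzodioxol-5-yl]allyloxy}-2-vinylbenzene | CC(C)[Si](C(C)C)(C(C)C)Oc1cc([C@H](C=C)Oc3cc(OCc4ccccc4)cc(OCc4ccccc4)c3C=C)cc2OC(c3ccccc3)(c3ccccc3)Oc12 | intermediate
12 | (2S)-5,7-bis(benzyloxy)-2-[2,2-diphenyl-7-(triisopropylsilyloxy)-1,3-benzodioxol-5-yl]-2H-chromene (flav-3-ene) | CC(C)[Si](C(C)C)(C(C)C)Oc1cc([C@H]3Oc4cc(OCc5ccccc5)cc(OCc5ccccc5)c4C=C3)cc2OC(c3ccccc3)(c3ccccc3)Oc12 | intermediate
13 | 2,3-trans-{5,7-bis(benzyloxy)-2-[2,2-diphenyl-7-(triisopropylsilyloxy)-1,3-benzodioxol-5-yl]chroman-3-yl}borane (boron trans to the C2 aryl group) | CC(C)[Si](C(C)C)(C(C)C)Oc1cc([C@H]3Oc4cc(OCc5ccccc5)cc(OCc5ccccc5)c4C[C@@H]3B)cc2OC(c3ccccc3)(c3ccccc3)Oc12 | intermediate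
14 | (2R,3S)-5,7-bis(benzyloxy)-2-[2,2-diphenyl-7-(triisopropylsilyloxy)-1,3-benzodioxol-5-yl]chroman-3-ol (2,3-trans) | CC(C)[Si](C(C)C)(C(C)C)Oc1cc([C@H]3Oc4cc(OCc5ccccc5)cc(OCc5ccccc5)c4C[C@@H]3O)cc2OC(c3ccccc3)(c3ccccc3)Oc12 | intermediate
15 | (2R)-5,7-bis(benzyloxy)-2-[2,2-diphenyl-7-(triisopropylsilyloxy)-1,3-benzodioxol-5-yl]chroman-3-one | CC(C)[Si](C(C)C)(C(C)C)Oc1cc([C@H]3Oc4cc(OCc5ccccc5)cc(OCc5ccccc5)c4CC3=O)cc2OC(c3ccccc3)(c3ccccc3)Oc12 | intermediate
16 | (2R,3R)-5,7-bis(benzyloxy)-2-[2,2-diphenyl-7-(triisopropylsilyloxy)-1,3-benzodioxol-5-yl]chroman-3-ol (2,3-cis) | CC(C)[Si](C(C)C)(C(C)C)Oc1cc([C@H]3Oc4cc(OCc5ccccc5)cc(OCc5ccccc5)c4C[C@H]3O)cc2OC(c3ccccc3)(c3ccccc3)Oc12 | intermediate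
17 | (2R,3R)-8-bromo-5,7-bis(benzyloxy)-2-[2,2-diphenyl-7-(triisopropylsilyloxy)-1,3-benzodioxol-5-yl]chroman-3-ol | CC(C)[Si](C(C)C)(C(C)C)Oc1cc([C@H]3Oc4c(Br)c(OCc5ccccc5)cc(OCc5ccccc5)c4C[C@H]3O)cc2OC(c3ccccc3)(c3ccccc3)Oc12 | intermediate
18 | (2R,3R)-8-bromo-5,7-bis(benzyloxy)-2-(7-hydroxy-2,2-diphenyl-1,3-benzodioxol-5-yl)chroman-3-ol | Oc1cc([C@H]3Oc4c(Br)c(OCc5ccccc5)cc(OCc5ccccc5)c4C[C@H]3O)cc2OC(c3ccccc3)(c3ccccc3)Oc12 | intermediate
19 | 3,4,5-tris(benzyloxy)benzoic acid | OC(=O)c1cc(OCc2ccccc2)c(OCc2ccccc2)c(OCc2ccccc2)c1 | starting material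
20 | (2R,3R)-8-bromo-5,7-bis(benzyloxy)-2-{2,2-diphenyl-7-[3,4,5-tris(benzyloxy)benzoyloxy]-1,3-benzodioxol-5-yl}chroman-3-yl 3,4,5-tris(benzyloxy)benzoate | O=C(Oc1cc([C@H]3Oc4c(Br)c(OCc5ccccc5)cc(OCc5ccccc5)c4C[C@H]3OC(=O)c3cc(OCc4ccccc4)c(OCc4ccccc4)c(OCc4ccccc4)c3)cc2OC(c3ccccc3)(c3ccccc3)Oc12)c1cc(OCc2ccccc2)c(OCc2ccccc2)c(OCc2ccccc2)c1 | intermediate
21 | (−)-epiafzelechin, (2R,3R)-2-(4-hydroxyphenyl)chroman-3,5,7-triol | C1c2c(O)cc(O)cc2O[C@H](c2ccc(O)cc2)[C@@H]1O | starting material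
22 | (2R,3R)-5,7-bis(benzyloxy)-2-[4-(benzyloxy)phenyl]chroman-3-ol (5,7,4′-tri-O-benzylepiafzelechin) | C1c2c(OCc3ccccc3)cc(OCc3ccccc3)cc2O[C@H](c2ccc(OCc3ccccc3)cc2)[C@@H]1O | intermediate
23 | 4β-(2-ethoxyethoxy)-5,7,4′-tri-O-benzylepiafzelechin (2,3-cis, 3,4-trans) | CCOCCO[C@H]1c2c(OCc3ccccc3)cc(OCc3ccccc3)cc2O[C@H](c2ccc(OCc3ccccc3)cc2)[C@@H]1O | intermediate
24 | 6,8-dibromo-4β-(2-ethoxyethoxy)-5,7,4′-tri-O-benzylepiafzelechin | CCOCCO[C@H]1c2c(OCc3ccccc3)c(Br)c(OCc3ccccc3)c(Br)c2O[C@H](c2ccc(OCc3ccccc3)cc2)[C@@H]1O | intermediate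
25 | fully protected tribromo dimer: 6,8-dibromo-5,7,4′-tri-O-benzylepiafzelechin-(4β→6)-[8-bromo-5,7-di-O-benzyl-4′,5′-O-diphenylmethylene-epigallocatechin 3,3′-bis(3,4,5-tri-O-benzylgallate)] | O=C(Oc1cc([C@H]2Oc3c(Br)c(OCc6ccccc6)c([C@H]4c5c(OCc6ccccc6)c(Br)c(OCc6ccccc6)c(Br)c5O[C@H](c5ccc(OCc6ccccc6)cc5)[C@@H]4O)c(OCc6ccccc6)c3C[C@H]2OC(=O)c2cc(OCc3ccccc3)c(OCc3ccccc3)c(OCc3ccccc3)c2)cc2OC(c3ccccc3)(c3ccccc3)Oc12)c1cc(OCc2ccccc2)c(OCc2ccccc2)c(OCc2ccccc2)c1 | intermediate
26 | (−)-epiafzelechin-(4β→6)-(−)-epigallocatechin 3,3′-di-O-gallate (CNP0290965.1; both galloyl groups on the lower unit, at O3 and O3′) | O=C(Oc1cc([C@H]2Oc3cc(O)c([C@H]4c5c(O)cc(O)cc5O[C@H](c5ccc(O)cc5)[C@@H]4O)c(O)c3C[C@H]2OC(=O)c2cc(O)c(O)c(O)c2)cc(O)c1O)c1cc(O)c(O)c(O)c1 | target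

**Step count**

Total: 20 steps. Longest linear sequence: 15 steps (steps 1–5, 8–15, 19, 20).

**Steps most likely to fail, with fallbacks**

Step 8 (iridium-catalysed etherification). The risk is loss of branched selectivity or of enantiopurity, because the hindered, very electron-rich aryloxide attacks slowly and the product ether can re-ionise at its doubly activated C2–O bond. The fallback sets out from 3 and 9 and comes back at 11. Addition of HC≡CMgBr to aldehyde 3 in THF gives the racemic propargylic alcohol F1, and Ac2O/pyridine converts it into the racemic propargylic acetate F2. Copper-catalysed enantioconvergent propargylic etherification of phenol 9 with F2 (CuOTf·0.5C6H6, chiral Ph-pybox, i-Pr2NEt, MeOH, low temperature) proceeds through a copper allenylidene and gives the (S)-propargyl aryl ether F3. Semihydrogenation of the terminal alkyne (H2, Pd/CaCO3 poisoned with Pb(OAc)2, quinoline) then gives 11.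

Step 19 (interflavan coupling). The risk is failed ionisation or failed C–C bond formation: the 6-bromo substituent pushes the 5-benzyloxy group over C4, both arenes are deactivated by bromine, and prolonged Lewis acid exposure may open the diphenylmethylene ketal. The fallback sets out from 23 and comes back at 26. Monobromination of 23 (NBS, 1.0 equiv, −78 °C) gives the 8-bromo ether F4, an electrophile class with precedent. Slow addition of F4 to three equivalents of 20 under the TMSOTf conditions gives the protected dibromo dimer F5; self-condensation through the free C6 of F4 is suppressed by the excess of 20, which is recovered. Hydrogenolysis of F5 under the conditions of step 20 gives 26.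

Step 20 (global hydrogenolysis). The risk is incomplete reaction over more than a dozen hydrogenolytic cleavages with bromide poisoning of the catalyst, acid-induced cleavage of the interflavan bond if buffering fails, or galloyl migration on the pyrogallol ring if the medium turns basic. The fallback sets out from 25 and comes back at 26. A radical chain hydrodebromination (Bu3SnH, AIBN, toluene, 90 °C) removes the three bromines first and leaves benzyl ethers, esters and the ketal untouched, giving the bromine-free protected dimer F6. Hydrogenolysis of F6 (H2, Pd(OH)2/C, THF/MeOH, no additive) then runs without any HBr and gives 26.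

**Further compounds**

F1 | step 8 | rac-1-[2,2-diphenyl-7-(triisopropylsilyloxy)-1,3-benzodioxol-5-yl]prop-2-yn-1-ol | OC(C#C)c1cc(O[Si](C(C)C)(C(C)C)C(C)C)c2OC(c3ccccc3)(c3ccccc3)Oc2c1
F2 | step 8 | rac-1-[2,2-diphenyl-7-(triisopropylsilyloxy)-1,3-benzodioxol-5-yl]prop-2-ynyl acetate | CC(=O)OC(C#C)c1cc(O[Si](C(C)C)(C(C)C)C(C)C)c2OC(c3ccccc3)(c3ccccc3)Oc2c1
F3 | step 8 | (S)-1,5-bis(benzyloxy)-3-{1-[2,2-diphenyl-7-(triisopropylsilyloxy)-1,3-benzodioxol-5-yl]prop-2-ynyloxy}-2-vinylbenzene | CC(C)[Si](C(C)C)(C(C)C)Oc1cc([C@H](C#C)Oc3cc(OCc4ccccc4)cc(OCc4ccccc4)c3C=C)cc2OC(c3ccccc3)(c3ccccc3)Oc12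
F4 | step 19 | 8-bromo-4β-(2-ethoxyethoxy)-5,7,4′-tri-O-benzylepiafzelechin | CCOCCO[C@H]1c2c(OCc3ccccc3)cc(OCc3ccccc3)c(Br)c2O[C@H](c2ccc(OCc3ccccc3)cc2)[C@@H]1O
F5 | step 19 | protected dibromo dimer (bromine at C8 of each unit; otherwise as 25) | O=C(Oc1cc([C@H]2Oc3c(Br)c(OCc6ccccc6)c([C@H]4c5c(OCc6ccccc6)cc(OCc6ccccc6)c(Br)c5O[C@H](c5ccc(OCc6ccccc6)cc5)[C@@H]4O)c(OCc6ccccc6)c3C[C@H]2OC(=O)c2cc(OCc3ccccc3)c(OCc3ccccc3)c(OCc3ccccc3)c2)cc2OC(c3ccccc3)(c3ccccc3)Oc12)c1cc(OCc2ccccc2)c(OCc2ccccc2)c(OCc2ccccc2)c1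
F6 | step 20 | bromine-free protected dimer (otherwise as 25) | O=C(Oc1cc([C@H]2Oc3cc(OCc6ccccc6)c([C@H]4c5c(OCc6ccccc6)cc(OCc6ccccc6)cc5O[C@H](c5ccc(OCc6ccccc6)cc5)[C@@H]4O)c(OCc6ccccc6)c3C[C@H]2OC(=O)c2cc(OCc3ccccc3)c(OCc3ccccc3)c(OCc3ccccc3)c2)cc2OC(c3ccccc3)(c3ccccc3)Oc12)c1cc(OCc2ccccc2)c(OCc2ccccc2)c(OCc2ccccc2)c1
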